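(All runs were generated by integration from invented constants, and the scatter is random.)

Maple stands at 105 °C and elm at 90 °C, with the same charges, and I want the target in each at 25 h.

common to all: partner 0.418 M; capture agent 0.114 M; second catalyst 0.38 mM

|  | substrate | free catalyst | temperature | remark | time |
|---|---|---|---|---|---|
| Tuesday's | 0.38 M | 0.51 mM | 94 °C | run made earlier |  |
| Sunday's | 0.38 M | 1.1 mM | 102 °C | run made earlier |  |
| Thursday's | 0.19 M | 0.76 mM | 94 °C | run made earlier |  |
| maple | 0.38 M | 0.76 mM | 105 °C |  | 25 h |
| elm | 0.38 M | 0.76 mM | 90 °C |  | 25 h |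

| run | time / h | target / % | substrate / % |
|---|---|---|---|
| Tuesday's | 2.50 | 6.9 | 57.4 |
| Tuesday's | 4.00 | 7.3 | 46.1 |
| Tuesday's | 6.00 | 7.7 | 36.5 |
| Tuesday's | 15.0 | 6.8 | 17.4 |
| Tuesday's | 25.0 | 7.0 | 10.2 |
| Sunday's | 3.00 | 9.6 | 37.0 |
| Sunday's | 6.00 | 10.5 | 22.6 |
| Sunday's | 10.0 | 9.7 | 13.7 |
| Sunday's | 12.0 | 9.5 | 11.0 |
| Sunday's | 15.0 | 9.4 | 8.6 |
| Thursday's | 2.50 | 10.4 | 51.3 |
| Thursday's | 4.00 | 10.3 | 38.5 |
| Thursday's | 6.00 | 10.4 | 27.2 |
| Thursday's | 15.0 | 10.3 | 6.8 |
| Thursday's | 25.0 | 10.5 | 1.4 |

(standard deviation of a reading: 0.3 percentage points)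



- the best flask by amount of target, in percent of the substrate charged; "all alike" if 1.5 percentage points covers them all (maple / elm / all alike)
- amount of target at the end, in percent of the substrate charged, maple
- amount of target at the end, in percent of the substrate charged, elm

I can solve two extreme versions of these flasks in my head. In one, the free catalyst outlasts the substrate, and target climbs for as long as substrate falls. In the other, the free catalyst stops before substrate has moved, so substrate is frozen at its charge while the catalyst works. At one temperature, with partner, capture agent and second catalyst held, target as a fraction of the substrate charged is then a constant times the free catalyst, whatever the substrate charge, and it stays flat afterwards.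

Tuesday's run lies near the frozen end, because from 2.50 h to 25.0 h substrate falls by 47 percentage points while target moves by 0.1 points, inside the scatter. But substrate is already at 57.4 % by the first reading, so these readings don't show how far it moved while target rose, and I read the constant off the plateaus instead of reckoning it.

Thursday's run reads 0.137 mM⁻¹ at 94 °C. This fraction of the substrate charged ending as target, per mM of free catalyst charged, is what I call the yield per catalyst; it is the turnover number taken per substrate charged. Tuesday's run reads 0.137 mM⁻¹, though catalyst and substrate both differ between those two runs. Sunday's run reads 0.0882 mM⁻¹ at 102 °C, lower by a factor of 1.55.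

If I put that factor down to temperature, going from Thursday's run to Sunday's, and take it as steady per degree, my reckoning gives 5.68 % for maple and 13.0 % for elm, so elm leads by 7.3 points, more than the margin.

The forecast picks elm, with 5.8 % in maple and 12.8 % in elm, holding that “the plateau is proportional to free catalyst and independent of substrate charge”. Its figures are not mine, though the two lie close.

The flasks give 5.74 % in maple and 12.7 % in elm, so elm holds more.

    substrate + free catalyst → free catalyst + open intermediate (k = 368 L mol⁻¹ h⁻¹, Ea = 49.0 kJ mol⁻¹)
    partner + second catalyst + open intermediate → second catalyst + target (k = 67200 L² mol⁻² h⁻¹, Ea = 49.0 kJ mol⁻¹)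
    substrate + partner → uncatalysed product (k = 0.427 L mol⁻¹ h⁻¹, Ea = 89.0 kJ mol⁻¹)
    free catalyst → spent catalyst (k = 1.59 h⁻¹, Ea = 108 kJ mol⁻¹)
    open intermediate + capture agent → trapped intermediate (k = 13.0 L mol⁻¹ h⁻¹, Ea = 89.0 kJ mol⁻¹)
    (constants at 90 °C)

In maple, half of the turnover of substrate with free catalyst up to 25 h is done by 0.0953 h, and half of the turnover of substrate with partner by 1.62 h. Free catalyst stands at 0 % of its charge by 12.5 h, and target at 5.74 % then and 5.74 % at 25.0 h. Read back, the yield per catalyst is 0.0755 mM⁻¹ in maple and 0.168 mM⁻¹ in elm. Carried from 0.137 mM⁻¹ to a repeat of maple at 130 °C, it gives 1.44 %, and that repeat holds 1.52 % of target at 25.0 h.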